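**Strategy**

Everything rests on the bond between the allylic CH2 and the carbinol carbon of the side chain. In the γ-butyrolactone ring (O1, C2–C5) the C2 carbonyl, the exocyclic C3=CH alkene and this CH2 make up a vinylogous enolate whose γ-carbon is the CH2, while the carbinol carbon is the carbonyl carbon of an (E)-2-methyl enal. One catalytic enantioselective vinylogous Mukaiyama aldol reaction therefore joins a 2-silyloxy-3-vinyl-4,5-dihydrofuran, made from 2-deoxy-D-ribonolactone (source of C4 and C5), to a nerol-derived enal that already carries the protected coumaryl ether, and it sets the C–C bond, the (R)-carbinol centre and the (E)-alkylidene geometry together.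

Key step: step 13

Remark: lactone positions are numbered O1, C2 (C=O), C3, C4, C5 throughout; 2-deoxy-D-ribono-1,4-lactone is taken as commercial (otherwise one step, Br2/H2O, from 2-deoxy-D-ribose).
Remark: the (R,R)-bisphosphoramide is assumed to direct attack to the Re face of the bound aldehyde, as is usual for this catalyst family; should the sense prove opposite, its (S,S)-enantiomer is used in step 13.

**Lactone fragment (steps 1–6)**

Step 1
Reactants: 1 2-deoxy-D-ribono-1,4-lactone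
Product: 2 (4S,5R)-4-(triethylsilyloxy)-5-[(triethylsilyloxy)methyl]oxolan-2-one
Conditions: TESCl (2.4 equiv), imidazole, DMF, 0 °C to rt
Reagents that add atoms: chlorotriethylsilane, CC[Si](Cl)(CC)CC
Why: Imidazole-promoted silyl ether formation on the primary and the secondary hydroxyl group should go to completion without touching C4 and C5, which are taken unchanged from the sugar lactone.

Step 2
Reactants: 2 (4S,5R)-4-(triethylsilyloxy)-5-[(triethylsilyloxy)methyl]oxolan-2-one
Product: 3 (2S,3S)-5-oxo-3-(triethylsilyloxy)oxolane-2-carbaldehyde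
Conditions: (COCl)2, DMSO, CH2Cl2, −78 to −40 °C; Et3N, −78 to 0 °C; crude product used at once
Reagents that add atoms: none
Why: In the Swern oxidation the chlorosulfonium salt should cleave only the unhindered primary TES ether and oxidise it in the same flask to the aldehyde while the secondary TES ether stays, and the α-centre should keep its configuration if the mixture is kept cold.

Step 3
Reactants: 3 (2S,3S)-5-oxo-3-(triethylsilyloxy)oxolane-2-carbaldehyde
Product: 4 (4S,5R)-5-(2-methylprop-1-en-1-yl)-4-(triethylsilyloxy)oxolan-2-one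
Conditions: i-PrPPh3I, n-BuLi, THF, 0 °C; then 3, −78 to 0 °C
Reagents that add atoms: isopropyltriphenylphosphonium iodide, CC(C)[P+](c1ccccc1)(c1ccccc1)c1ccccc1.[I-]
Why: Wittig olefination with the non-stabilised isopropylidene ylide should take the aldehyde far faster than the lactone carbonyl, leaves no alkene geometry to control, and at low temperature should not enolise the α-oxygenated aldehyde, so C5 is retained.

Step 4
Reactants: 4 (4S,5R)-5-(2-methylprop-1-en-1-yl)-4-(triethylsilyloxy)oxolan-2-one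
Product: 5 (3S,4S,5R)-3-(1-hydroxyethyl)-5-(2-methylprop-1-en-1-yl)-4-(triethylsilyloxy)oxolan-2-one (3,4-trans; both carbinol epimers)
Conditions: LDA, THF, −78 °C; CH3CHO, −78 °C; aq. NH4Cl
Reagents that add atoms: acetaldehyde, CC=O
Why: Aldol addition of the lithium lactone enolate, in which the aldehyde should enter anti to the C4 silyloxy group; both new centres are removed in step 5, and −78 °C suppresses β-elimination of the silyloxy group.

Step 5
Reactants: 5 (3S,4S,5R)-3-(1-hydroxyethyl)-5-(2-methylprop-1-en-1-yl)-4-(triethylsilyloxy)oxolan-2-one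
Product: 7 (3E,4S,5R)-3-ethylidene-5-(2-methylprop-1-en-1-yl)-4-(triethylsilyloxy)oxolan-2-one, via mesylate 6 (not isolated)
Conditions: MsCl, Et3N, CH2Cl2, 0 °C; then DBU, rt
Reagents that add atoms: none
Why: Mesylation followed by DBU-induced E1cB elimination should give the conjugated ethylidene lactone, mainly as the E isomer, and either geometric isomer leads to the same dienolate in step 6.

Step 6
Reactants: 7 (3E,4S,5R)-3-ethylidene-5-(2-methylprop-1-en-1-yl)-4-(triethylsilyloxy)oxolan-2-one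
Product: 8 tert-butyl{[(4S,5R)-3-ethenyl-5-(2-methylprop-1-en-1-yl)-4-(triethylsilyloxy)-4,5-dihydrofuran-2-yl]oxy}dimethylsilane
Conditions: LDA, THF, −78 °C; TBSCl, DMPU, −78 to 0 °C; pentane, filtration under Ar, used directly
Reagents that add atoms: tert-butyldimethylsilyl chloride, CC(C)(C)[Si](C)(C)Cl
Why: γ-Deprotonation of the α-alkylidene lactone gives the extended lithium dienolate, which is silylated on oxygen (silyl ketene acetal formation as for tiglate-type esters); cold trapping should keep the β-silyloxy enolate from eliminating, and C4 and C5 are untouched.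

**Aldehyde fragment (steps 7–12)**

Step 7
Reactants: 9 methyl (2E)-3-(4-hydroxyphenyl)prop-2-enoate
Product: 10 methyl (2E)-3-[4-(triisopropylsilyloxy)phenyl]prop-2-enoate
Conditions: TIPSCl, imidazole, DMF, rt
Reagents that add atoms: chlorotriisopropylsilane, CC(C)[Si](Cl)(C(C)C)C(C)C
Why: Silylation of the phenol; the bulky TIPS group is chosen because it should survive the alkoxide of step 10 and the Lewis acid of step 13.

Step 8
Reactants: 10 methyl (2E)-3-[4-(triisopropylsilyloxy)phenyl]prop-2-enoate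
Product: 11 (2E)-3-[4-(triisopropylsilyloxy)phenyl]prop-2-en-1-ol
Conditions: DIBAL-H (2.2 equiv), CH2Cl2, −78 °C; Rochelle salt
Reagents that add atoms: none
Why: DIBAL-H reduces the conjugated ester by 1,2-addition to the allylic alcohol without touching the E alkene or the aryl silyl ether.

Step 9
Reactants: 12 nerol
Product: 13 neryl bromide, (2Z)-1-bromo-3,7-dimethylocta-2,6-diene
Conditions: PBr3, Et2O, −10 °C; used crude
Reagents that add atoms: phosphorus tribromide, BrP(Br)Br
Why: Bromide displaces the phosphite ester of the primary allylic alcohol by SN2 at low temperature, which should keep the Z geometry and limit allylic transposition.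

Step 10
Reactants: 11 (2E)-3-[4-(triisopropylsilyloxy)phenyl]prop-2-en-1-ol; 13 neryl bromide
Product: 14 triisopropyl{4-[(1E)-3-{[(2Z)-3,7-dimethylocta-2,6-dien-1-yl]oxy}prop-1-en-1-yl]phenoxy}silane
Conditions: NaH, THF, 0 °C; 13, Bu4NI (cat.), 0 °C to rt
Reagents that add atoms: none
Why: Williamson ether synthesis, in which SN2 attack of the sodium alkoxide on the primary allylic bromide should give the unsymmetrical diallyl ether with both alkene geometries retained.

Step 11
Reactants: 14 triisopropyl{4-[(1E)-3-{[(2Z)-3,7-dimethylocta-2,6-dien-1-yl]oxy}prop-1-en-1-yl]phenoxy}silane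
Product: 15 (2E,6Z)-2,6-dimethyl-8-({(2E)-3-[4-(triisopropylsilyloxy)phenyl]prop-2-en-1-yl}oxy)octa-2,6-dien-1-ol
Conditions: SeO2 (cat.), t-BuOOH, salicylic acid (cat.), CH2Cl2, 0 °C to rt
Reagents that add atoms: selenium dioxide, O=[Se]=O (catalytic oxygen carrier); tert-butyl hydroperoxide, CC(C)(C)OO (terminal oxygen source)
Why: Allylic oxidation (ene reaction then [2,3]-sigmatropic shift) should select the E-methyl group of the terminal, most electron-rich trisubstituted alkene, as is usual for neryl and geranyl ethers, which fixes the E geometry; any enal already formed converges in step 12.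

Step 12
Reactants: 15 (2E,6Z)-2,6-dimethyl-8-({(2E)-3-[4-(triisopropylsilyloxy)phenyl]prop-2-en-1-yl}oxy)octa-2,6-dien-1-ol
Product: 16 (2E,6Z)-2,6-dimethyl-8-({(2E)-3-[4-(triisopropylsilyloxy)phenyl]prop-2-en-1-yl}oxy)octa-2,6-dienal
Conditions: MnO2, CH2Cl2, rt
Reagents that add atoms: none
Why: MnO2 oxidises only the allylic alcohol to the conjugated aldehyde and leaves the ethers, the other alkenes and the silyl ether alone.

**Fragment union and endgame (steps 13–17)**

Step 13
Reactants: 8 tert-butyl{[(4S,5R)-3-ethenyl-5-(2-methylprop-1-en-1-yl)-4-(triethylsilyloxy)-4,5-dihydrofuran-2-yl]oxy}dimethylsilane; 16 (2E,6Z)-2,6-dimethyl-8-({(2E)-3-[4-(triisopropylsilyloxy)phenyl]prop-2-en-1-yl}oxy)octa-2,6-dienal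
Product: 17 (3E,4S,5R)-3-[(3R,4E,8Z)-3-hydroxy-4,8-dimethyl-10-({(2E)-3-[4-(triisopropylsilyloxy)phenyl]prop-2-en-1-yl}oxy)deca-4,8-dien-1-ylidene]-5-(2-methylprop-1-en-1-yl)-4-(triethylsilyloxy)oxolan-2-one
Conditions: SiCl4 (1.1 equiv), (R,R)-bisphosphoramide (pentamethylene-linked bis(N,N'-dimethyl-1,1'-binaphthyl-2,2'-diamine phosphoramide), 5 mol %), i-Pr2NEt (10 mol %), CH2Cl2, −78 °C; aq. KF/NaHCO3
Reagents that add atoms: none
Why: The chiral bisphosphoramide binds SiCl4 and expels chloride, the resulting chiral trichlorosilyl cation activates aldehyde 16, the terminal CH2 of the 3-vinyl group of 8 (the γ-carbon of the dienolate) attacks the carbonyl carbon through an open transition state, and chloride then removes the TBS group so that the lactone C=O and the exocyclic C3=CH bond appear together. The closest known reaction type is the Lewis-base-catalysed, SiCl4-mediated vinylogous Mukaiyama aldol addition of α-substituted ester dienol silyl ethers to conjugated aldehydes. No ring is closed. The one new stereocentre, the carbinol carbon, is set by the catalyst, which is expected to expose the Re face of the bound aldehyde and so give the (R)-alcohol, while C4 and C5 lie too far from the reacting terminus to interfere. γ- over α-attack is secured by the hindered, fully substituted C3 and the bulk of the catalyst-bound electrophile, 1,2- over 1,4-addition by carbonyl activation of the α-methyl enal, and the E geometry by reaction through the s-trans diene conformer that keeps the vinyl terminus away from the OTBS group. The amine-buffered conditions at −78 °C are chosen so that the acid-labile cinnamyl ether and the TES and TIPS ethers survive.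

Step 14
Reactants: 17 (3E,4S,5R)-3-[(3R,4E,8Z)-3-hydroxy-4,8-dimethyl-10-({(2E)-3-[4-(triisopropylsilyloxy)phenyl]prop-2-en-1-yl}oxy)deca-4,8-dien-1-ylidene]-5-(2-methylprop-1-en-1-yl)-4-(triethylsilyloxy)oxolan-2-one
Product: 18 (3E,4S,5R)-3-[(3R,4E,8Z)-3-(tert-butyldimethylsilyloxy)-4,8-dimethyl-10-({(2E)-3-[4-(triisopropylsilyloxy)phenyl]prop-2-en-1-yl}oxy)deca-4,8-dien-1-ylidene]-5-(2-methylprop-1-en-1-yl)-4-(triethylsilyloxy)oxolan-2-one
Conditions: TBSOTf, 2,6-lutidine, CH2Cl2, −78 °C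
Reagents that add atoms: tert-butyldimethylsilyl triflate, CC(C)(C)[Si](C)(C)OS(=O)(=O)C(F)(F)F
Why: Silylation of the new secondary allylic alcohol with the silyl triflate; TBS is chosen so that the TES ether at C4 can be removed selectively in the next step.

Step 15
Reactants: 18 (3E,4S,5R)-3-[(3R,4E,8Z)-3-(tert-butyldimethylsilyloxy)-4,8-dimethyl-10-({(2E)-3-[4-(triisopropylsilyloxy)phenyl]prop-2-en-1-yl}oxy)deca-4,8-dien-1-ylidene]-5-(2-methylprop-1-en-1-yl)-4-(triethylsilyloxy)oxolan-2-one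
Product: 19 (3E,4S,5R)-3-[(3R,4E,8Z)-3-(tert-butyldimethylsilyloxy)-4,8-dimethyl-10-({(2E)-3-[4-(triisopropylsilyloxy)phenyl]prop-2-en-1-yl}oxy)deca-4,8-dien-1-ylidene]-4-hydroxy-5-(2-methylprop-1-en-1-yl)oxolan-2-one
Conditions: PPTS (cat.), MeOH/CH2Cl2, 0 °C to rt
Reagents that add atoms: none
Why: Mild acid-catalysed methanolysis cleaves the secondary TES ether much faster than the secondary TBS ether or the aryl TIPS ether (selective desilylation), and PPTS should be too weak to ionise the cinnamyl ether.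

Step 16
Reactants: 19 (3E,4S,5R)-3-[(3R,4E,8Z)-3-(tert-butyldimethylsilyloxy)-4,8-dimethyl-10-({(2E)-3-[4-(triisopropylsilyloxy)phenyl]prop-2-en-1-yl}oxy)deca-4,8-dien-1-ylidene]-4-hydroxy-5-(2-methylprop-1-en-1-yl)oxolan-2-one
Product: 20 (2R,3S,4E)-4-[(3R,4E,8Z)-3-(tert-butyldimethylsilyloxy)-4,8-dimethyl-10-({(2E)-3-[4-(triisopropylsilyloxy)phenyl]prop-2-en-1-yl}oxy)deca-4,8-dien-1-ylidene]-2-(2-methylprop-1-en-1-yl)-5-oxooxolan-3-yl acetate
Conditions: Ac2O, pyridine, DMAP (cat.), CH2Cl2, 0 °C to rt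
Reagents that add atoms: acetic anhydride, CC(=O)OC(C)=O
Why: DMAP-catalysed acetylation of the only free hydroxyl group; the carbinol carbon cannot epimerise because the neighbouring ring carbon is sp2.

Step 17
Reactants: 20 (2R,3S,4E)-4-[(3R,4E,8Z)-3-(tert-butyldimethylsilyloxy)-4,8-dimethyl-10-({(2E)-3-[4-(triisopropylsilyloxy)phenyl]prop-2-en-1-yl}oxy)deca-4,8-dien-1-ylidene]-2-(2-methylprop-1-en-1-yl)-5-oxooxolan-3-yl acetate
Product: 21 (2R,3S,4E)-4-[(3R,4E,8Z)-3-hydroxy-10-{[(2E)-3-(4-hydroxyphenyl)prop-2-en-1-yl]oxy}-4,8-dimethyldeca-4,8-dien-1-ylidene]-2-(2-methylprop-1-en-1-yl)-5-oxooxolan-3-yl acetate (CNP0237370.1)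
Conditions: TBAF, AcOH (1:1), THF, 0 °C to rt
Reagents that add atoms: none
Why: Fluoride cleaves the aryl TIPS and the secondary TBS ether, and buffering with acetic acid should keep the medium from becoming basic enough to cleave the acetate or to add the phenoxide to the alkylidene lactone.

**Compound list**

1 | 2-deoxy-D-ribono-1,4-lactone, (4S,5R)-4-hydroxy-5-(hydroxymethyl)oxolan-2-one | O[C@H]1CC(=O)O[C@@H]1CO | starting material
2 | (4S,5R)-4-(triethylsilyloxy)-5-[(triethylsilyloxy)methyl]oxolan-2-one | CC[Si](CC)(CC)O[C@H]1CC(=O)O[C@@H]1CO[Si](CC)(CC)CC | intermediate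
3 | (2S,3S)-5-oxo-3-(triethylsilyloxy)oxolane-2-carbaldehyde | CC[Si](CC)(CC)O[C@H]1CC(=O)O[C@@H]1C=O | intermediate
4 | (4S,5R)-5-(2-methylprop-1-en-1-yl)-4-(triethylsilyloxy)oxolan-2-one | CC[Si](CC)(CC)O[C@H]1CC(=O)O[C@@H]1C=C(C)C | intermediate
5 | (3S,4S,5R)-3-(1-hydroxyethyl)-5-(2-methylprop-1-en-1-yl)-4-(triethylsilyloxy)oxolan-2-one (3,4-trans; both carbinol epimers) | CC[Si](CC)(CC)O[C@H]1[C@H](C(C)O)C(=O)O[C@@H]1C=C(C)C | intermediate
6 | 1-[(4S,5R)-5-(2-methylprop-1-en-1-yl)-2-oxo-4-(triethylsilyloxy)oxolan-3-yl]ethyl methanesulfonate (3,4-trans) | CC[Si](CC)(CC)O[C@H]1[C@H](C(C)OS(C)(=O)=O)C(=O)O[C@@H]1C=C(C)C | intermediate (not isolated)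
7 | (3E,4S,5R)-3-ethylidene-5-(2-methylprop-1-en-1-yl)-4-(triethylsilyloxy)oxolan-2-one | CC[Si](CC)(CC)O[C@H]1/C(=C\C)C(=O)O[C@@H]1C=C(C)C | intermediate
8 | tert-butyl{[(4S,5R)-3-ethenyl-5-(2-methylprop-1-en-1-yl)-4-(triethylsilyloxy)-4,5-dihydrofuran-2-yl]oxy}dimethylsilane | CC[Si](CC)(CC)O[C@H]1C(C=C)=C(O[Si](C)(C)C(C)(C)C)O[C@@H]1C=C(C)C | intermediate
9 | methyl (2E)-3-(4-hydroxyphenyl)prop-2-enoate (methyl p-coumarate) | COC(=O)/C=C/c1ccc(O)cc1 | starting material
10 | methyl (2E)-3-[4-(triisopropylsilyloxy)phenyl]prop-2-enoate | COC(=O)/C=C/c1ccc(O[Si](C(C)C)(C(C)C)C(C)C)cc1 | intermediate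
11 | (2E)-3-[4-(triisopropylsilyloxy)phenyl]prop-2-en-1-ol | OC/C=C/c1ccc(O[Si](C(C)C)(C(C)C)C(C)C)cc1 | intermediate
12 | nerol, (2Z)-3,7-dimethylocta-2,6-dien-1-ol | CC(C)=CCC/C(C)=C\CO | starting material
13 | neryl bromide, (2Z)-1-bromo-3,7-dimethylocta-2,6-diene | CC(C)=CCC/C(C)=C\CBr | intermediate
14 | triisopropyl{4-[(1E)-3-{[(2Z)-3,7-dimethylocta-2,6-dien-1-yl]oxy}prop-1-en-1-yl]phenoxy}silane | CC(C)=CCC/C(C)=C\COC/C=C/c1ccc(O[Si](C(C)C)(C(C)C)C(C)C)cc1 | intermediate
15 | (2E,6Z)-2,6-dimethyl-8-({(2E)-3-[4-(triisopropylsilyloxy)phenyl]prop-2-en-1-yl}oxy)octa-2,6-dien-1-ol | OC/C(C)=C/CC/C(C)=C\COC/C=C/c1ccc(O[Si](C(C)C)(C(C)C)C(C)C)cc1 | intermediate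
16 | (2E,6Z)-2,6-dimethyl-8-({(2E)-3-[4-(triisopropylsilyloxy)phenyl]prop-2-en-1-yl}oxy)octa-2,6-dienal | O=C/C(C)=C/CC/C(C)=C\COC/C=C/c1ccc(O[Si](C(C)C)(C(C)C)C(C)C)cc1 | intermediate
17 | (3E,4S,5R)-3-[(3R,4E,8Z)-3-hydroxy-4,8-dimethyl-10-({(2E)-3-[4-(triisopropylsilyloxy)phenyl]prop-2-en-1-yl}oxy)deca-4,8-dien-1-ylidene]-5-(2-methylprop-1-en-1-yl)-4-(triethylsilyloxy)oxolan-2-one | CC[Si](CC)(CC)O[C@H]1/C(=C\C[C@@H](O)/C(C)=C/CC/C(C)=C\COC/C=C/c2ccc(O[Si](C(C)C)(C(C)C)C(C)C)cc2)C(=O)O[C@@H]1C=C(C)C | intermediate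
18 | (3E,4S,5R)-3-[(3R,4E,8Z)-3-(tert-butyldimethylsilyloxy)-4,8-dimethyl-10-({(2E)-3-[4-(triisopropylsilyloxy)phenyl]prop-2-en-1-yl}oxy)deca-4,8-dien-1-ylidene]-5-(2-methylprop-1-en-1-yl)-4-(triethylsilyloxy)oxolan-2-one | CC[Si](CC)(CC)O[C@H]1/C(=C\C[C@@H](O[Si](C)(C)C(C)(C)C)/C(C)=C/CC/C(C)=C\COC/C=C/c2ccc(O[Si](C(C)C)(C(C)C)C(C)C)cc2)C(=O)O[C@@H]1C=C(C)C | intermediate
19 | (3E,4S,5R)-3-[(3R,4E,8Z)-3-(tert-butyldimethylsilyloxy)-4,8-dimethyl-10-({(2E)-3-[4-(triisopropylsilyloxy)phenyl]prop-2-en-1-yl}oxy)deca-4,8-dien-1-ylidene]-4-hydroxy-5-(2-methylprop-1-en-1-yl)oxolan-2-one | O[C@H]1/C(=C\C[C@@H](O[Si](C)(C)C(C)(C)C)/C(C)=C/CC/C(C)=C\COC/C=C/c2ccc(O[Si](C(C)C)(C(C)C)C(C)C)cc2)C(=O)O[C@@H]1C=C(C)C | intermediate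
20 | (2R,3S,4E)-4-[(3R,4E,8Z)-3-(tert-butyldimethylsilyloxy)-4,8-dimethyl-10-({(2E)-3-[4-(triisopropylsilyloxy)phenyl]prop-2-en-1-yl}oxy)deca-4,8-dien-1-ylidene]-2-(2-methylprop-1-en-1-yl)-5-oxooxolan-3-yl acetate | CC(=O)O[C@H]1/C(=C\C[C@@H](O[Si](C)(C)C(C)(C)C)/C(C)=C/CC/C(C)=C\COC/C=C/c2ccc(O[Si](C(C)C)(C(C)C)C(C)C)cc2)C(=O)O[C@@H]1C=C(C)C | intermediate
21 | (2R,3S,4E)-4-[(3R,4E,8Z)-3-hydroxy-10-{[(2E)-3-(4-hydroxyphenyl)prop-2-en-1-yl]oxy}-4,8-dimethyldeca-4,8-dien-1-ylidene]-2-(2-methylprop-1-en-1-yl)-5-oxooxolan-3-yl acetate (CNP0237370.1) | CC(=O)O[C@H]1/C(=C\C[C@@H](O)/C(C)=C/CC/C(C)=C\COC/C=C/c2ccc(O)cc2)C(=O)O[C@@H]1C=C(C)C | target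

**Step count**

Total: 17 steps. Longest linear sequence: 11 steps (steps 1–6, then 13–17).

**Steps most likely to fail**

Step 13 (key step). The hindered cyclic dienolate may discriminate poorly between the aldehyde faces or react sluggishly with the catalyst-bound aldehyde; some Z alkylidene may form; and the silyl cation may ionise the electron-rich cinnamyl ether. Fallback: setting out from 8 and 16, the same partners would be joined under an achiral Lewis acid (BF3·OEt2, CH2Cl2/Et2O, −78 °C). This should give the adduct as a mixture of carbinol epimers, (3E,4S,5R)-3-[(4E,8Z)-3-hydroxy-4,8-dimethyl-10-(aryl-allyloxy)deca-4,8-dien-1-ylidene] lactone F1. Buffered Dess–Martin oxidation (NaHCO3, CH2Cl2, 0 °C) would convert both epimers to the α-methyl enone F2, which would be reduced at once with (S)-Me-CBS and catecholborane (toluene, −78 °C). With the alkenyl group as the large substituent this should give the (R)-alcohol, so the route is rejoined at 17.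

Step 3 (with the aldehyde made in step 2). The basic, hindered ylide may enolise the α-oxygenated aldehyde, which would epimerise C5 or expel the C4 silyloxy group by β-elimination. Fallback: setting out from 3, a non-basic Takai–Lombardo methylenation (Zn, CH2Br2, TiCl4, THF/CH2Cl2, 0 °C) would give the vinyl lactone (4S,5R)-5-ethenyl-4-(triethylsilyloxy)oxolan-2-one F3. Cross-metathesis of F3 with 2-methyl-2-butene (Grubbs second-generation catalyst, 40 °C) would then install the 2-methylpropenyl group and rejoin the route at 4.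

Step 11. The allylic oxidation may lose site selectivity (attack at the cinnamyl CH2 or at the internal neryl alkene) or over-oxidise the electron-rich styrene unit. Fallback: setting out from 14, one equivalent of mCPBA (NaHCO3, CH2Cl2, −20 °C) should epoxidise the terminal, most electron-rich alkene to the epoxide F4 (racemic at the oxirane carbon). Periodic acid (THF/H2O, 0 °C) would cleave F4 to the aldehyde (4Z)-4-methyl-6-({(2E)-3-[4-(triisopropylsilyloxy)phenyl]prop-2-en-1-yl}oxy)hex-4-enal F5. A Wittig reaction of F5 with 2-(triphenylphosphoranylidene)propanal (toluene, 80 °C) should give the (E)-enal directly, rejoining the route at 16 and bypassing 15.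

**Further compounds**

F1 | step 13 | (3E,4S,5R)-3-[(4E,8Z)-3-hydroxy-4,8-dimethyl-10-({(2E)-3-[4-(triisopropylsilyloxy)phenyl]prop-2-en-1-yl}oxy)deca-4,8-dien-1-ylidene]-5-(2-methylprop-1-en-1-yl)-4-(triethylsilyloxy)oxolan-2-one, mixture of carbinol epimers | CC[Si](CC)(CC)O[C@H]1/C(=C\CC(O)/C(C)=C/CC/C(C)=C\COC/C=C/c2ccc(O[Si](C(C)C)(C(C)C)C(C)C)cc2)C(=O)O[C@@H]1C=C(C)C
F2 | step 13 | (3E,4S,5R)-3-[(4E,8Z)-4,8-dimethyl-3-oxo-10-({(2E)-3-[4-(triisopropylsilyloxy)phenyl]prop-2-en-1-yl}oxy)deca-4,8-dien-1-ylidene]-5-(2-methylprop-1-en-1-yl)-4-(triethylsilyloxy)oxolan-2-one | CC[Si](CC)(CC)O[C@H]1/C(=C\CC(=O)/C(C)=C/CC/C(C)=C\COC/C=C/c2ccc(O[Si](C(C)C)(C(C)C)C(C)C)cc2)C(=O)O[C@@H]1C=C(C)C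
F3 | step 3 | (4S,5R)-5-ethenyl-4-(triethylsilyloxy)oxolan-2-one | CC[Si](CC)(CC)O[C@H]1CC(=O)O[C@@H]1C=C
F4 | step 11 | triisopropyl{4-[(1E)-3-{[(2Z)-5-(3,3-dimethyloxiran-2-yl)-3-methylpent-2-en-1-yl]oxy}prop-1-en-1-yl]phenoxy}silane (racemic at the oxirane carbon) | CC1(C)OC1CC/C(C)=C\COC/C=C/c1ccc(O[Si](C(C)C)(C(C)C)C(C)C)cc1
F5 | step 11 | (4Z)-4-methyl-6-({(2E)-3-[4-(triisopropylsilyloxy)phenyl]prop-2-en-1-yl}oxy)hex-4-enal | O=CCC/C(C)=C\COC/C=C/c1ccc(O[Si](C(C)C)(C(C)C)C(C)C)cc1
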